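The route rests on cutting both bonds between the catechol ring and the carbocycle: C4a–C4 (to the vinylic CH) and C8a–C1 (to the stereocentre that carries the pyranone). The key step forms both in one pot: a 4,5-dimethoxy-1,2-phenylenediboronate, a 1,2-dinucleophile, is annulated onto an acyclic four-carbon dienyl tosylate by Pd-catalysed Suzuki coupling at C4 and Rh/BINAP-catalysed conjugate addition of the second aryl–boron bond to C1. It exploits that the ring-fusion carbons C4a/C8a are adjacent and that C1 is the β-carbon of the C2 ester (C1=C2–CO2Me). The precursor is an (E,E)-bis(ylidene)succinate bearing the pyranone and an enol tosylate; C2 epimerisation and BBr3 demethylation finish.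

Key step: step 7

Assumption: atom numbers (C1–C4, C4a, C8a) are those of the 1,2-dihydronaphthalene ring of the target, and the ligand enantiomer in the Rh/BINAP cyclisation is taken to be the one that delivers the 1R series.

Step 1
Reactants: 1 methyl 3-methylbut-2-enoate; 2 dimethyl oxalate
Product: 3 methyl 4-methyl-2-oxo-2H-pyran-6-carboxylate
Conditions: KOMe, Et2O, 0 °C to rt; then conc. HCl, 60 °C
Reagents that add atoms: none
Why: Vinylogous Claisen condensation of the γ-deprotonated enoate with the oxalate gives the enolate of the 5-oxohex-2-enedioate, and acid then closes the enol oxygen onto the enoate ester (enol lactonisation) to the 2-pyranone, with no stereocentre formed.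

Step 2
Reactants: 3 methyl 4-methyl-2-oxo-2H-pyran-6-carboxylate
Product: 4 methyl 4-formyl-2-oxo-2H-pyran-6-carboxylate
Conditions: SeO2, 1,4-dioxane, 100 °C
Reagents that add atoms: selenium dioxide, O=[Se]=O
Why: Riley oxidation of the only allylic methyl group (vinylogous to the lactone carbonyl) by ene reaction and [2,3]-shift should give the aldehyde, as it does for 4-methylcoumarins.

Step 3
Reactants: 4 methyl 4-formyl-2-oxo-2H-pyran-6-carboxylate; 5 dimethyl 2-(dimethoxyphosphoryl)butanedioate
Product: 6 dimethyl (E)-2-{[6-(methoxycarbonyl)-2-oxo-2H-pyran-4-yl]methylidene}butanedioate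
Conditions: NaH, THF, 0 °C to rt
Reagents that add atoms: none
Why: Horner–Wadsworth–Emmons olefination of the electron-poor aldehyde with the phosphonosuccinate anion should give the trisubstituted alkene with the pyranone trans to the C2 ester, the usual (E) outcome for stabilised phosphonates.

Step 4
Reactants: 6 dimethyl (E)-2-{[6-(methoxycarbonyl)-2-oxo-2H-pyran-4-yl]methylidene}butanedioate
Product: 7 dimethyl 2-formyl-3-{(E)-[6-(methoxycarbonyl)-2-oxo-2H-pyran-4-yl]methylidene}butanedioate (enolised at C3)
Conditions: TiCl4, Et3N, HCO2Me, CH2Cl2, −10 °C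
Reagents that add atoms: methyl formate, COC=O
Why: Titanium-mediated crossed Claisen formylation soft-enolises the only enolisable position (the succinate CH2, future C3) and the titanium enolate is acylated by methyl formate to bring in C4; the C3 centre is enolised and is destroyed in step 5.

Step 5
Reactants: 7 dimethyl 2-formyl-3-{(E)-[6-(methoxycarbonyl)-2-oxo-2H-pyran-4-yl]methylidene}butanedioate
Product: 8 dimethyl (2E,3E)-2-{[6-(methoxycarbonyl)-2-oxo-2H-pyran-4-yl]methylidene}-3-{[(4-methylbenzenesulfonyl)oxy]methylidene}butanedioate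
Conditions: TsCl, N-methylimidazole, Et3N, MeCN, −10 °C
Reagents that add atoms: 4-methylbenzenesulfonyl chloride, Cc1ccc(S(=O)(=O)Cl)cc1
Why: Enol tosylation of the α-formyl ester under non-chelating amine conditions should give the (E)-enol tosylate (tosyloxy anti to the C3 ester and therefore cis to C2), which is the geometry the later ring closure needs.

Step 6
Reactants: 9 1,2-dibromo-4,5-dimethoxybenzene
Product: 10 2,2'-(4,5-dimethoxy-1,2-phenylene)bis(4,4,5,5-tetramethyl-1,3,2-dioxaborolane)
Conditions: B2pin2, Pd(dppf)Cl2 (5 mol%), KOAc, 1,4-dioxane, 100 °C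
Reagents that add atoms: bis(pinacolato)diboron, CC1(C)OB(B2OC(C)(C)C(C)(C)O2)OC1(C)C
Why: Double Miyaura borylation (oxidative addition, acetate-assisted transmetalation, reductive elimination at each C–Br bond) turns the dibromide into the 1,2-dinucleophile, with no stereocentre involved.

Step 7
Reactants: 8 dimethyl (2E,3E)-2-{[6-(methoxycarbonyl)-2-oxo-2H-pyran-4-yl]methylidene}-3-{[(4-methylbenzenesulfonyl)oxy]methylidene}butanedioate; 10 2,2'-(4,5-dimethoxy-1,2-phenylene)bis(4,4,5,5-tetramethyl-1,3,2-dioxaborolane)
Product: 12 dimethyl (1R,2R)-6,7-dimethoxy-1-[6-(methoxycarbonyl)-2-oxo-2H-pyran-4-yl]-1,2-dihydronaphthalene-2,3-dicarboxylate (cis), via ortho-borylated bis(ylidene)succinate 11 (not isolated)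
Conditions: Pd(OAc)2 (5 mol%), XPhos, [Rh(cod)OH]2 (3 mol%), BINAP (enantiomer giving (1R,2R)-12), K3PO4, 1,4-dioxane/H2O 10:1, 50 °C
Reagents that add atoms: none
Why: Zerovalent palladium inserts into the enol tosylate C–O bond of 8, one boron of 10 transmetalates and reductive elimination forms C4a–C4 with retention of the (E)-geometry (Suzuki–Miyaura coupling of an enol tosylate) to give 11; the rhodium hydroxide then transmetalates the remaining ortho boron and the aryl–rhodium adds across C1=C2, aryl to C1 (β to the C2 ester), to give an oxa-π-allyl rhodium enolate that water protonates at C2, regenerating Rh–OH. The closest known reactions are rhodium/BINAP-catalysed asymmetric conjugate addition of aryl boronates, including intramolecular endo cases, and one-pot rhodium/palladium dual catalysis with boron reagents. The carbocycle closes in the 6-endo-trig mode (C8a, C1, C2, C3, C4, C4a; both carbons of the C1=C2 acceptor lie in the new ring). C1 is set by the BINAP–rhodium complex, which selects the face of C1=C2 for aryl delivery; C2 is set by substrate-controlled protonation anti to the pseudo-axial pyranone, so the cis ester 12 is expected, possibly with some 13. The step needs aryl delivery to C1 and not to C2 (5-exo), which the ester-stabilised rhodium enolate and the fully substituted C2 should secure, and mono-coupling at palladium, which the ortho-boryl hindrance of 11 should secure; the 2-pyranone, a diene towards arynes and a basic site towards strong acids, should be inert under these conditions.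

Step 8
Reactants: 12 dimethyl (1R,2R)-6,7-dimethoxy-1-[6-(methoxycarbonyl)-2-oxo-2H-pyran-4-yl]-1,2-dihydronaphthalene-2,3-dicarboxylate (cis)
Product: 13 dimethyl (1R,2S)-6,7-dimethoxy-1-[6-(methoxycarbonyl)-2-oxo-2H-pyran-4-yl]-1,2-dihydronaphthalene-2,3-dicarboxylate (trans)
Conditions: DBU (0.2 equiv), CH2Cl2, −20 °C to 0 °C
Reagents that add atoms: none
Why: Base-mediated epimerisation under thermodynamic control: the C2 proton is the α-proton of an ester whose enolate extends over C3=C4 and the arene, so reversible deprotonation and reprotonation should give the more stable trans isomer, while the C1 proton, γ to the lactone carbonyl and removable only with more reorganisation, is expected to exchange more slowly and leave C1 intact.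

Step 9
Reactants: 13 dimethyl (1R,2S)-6,7-dimethoxy-1-[6-(methoxycarbonyl)-2-oxo-2H-pyran-4-yl]-1,2-dihydronaphthalene-2,3-dicarboxylate (trans)
Product: 14 (1R,2S)-1-(6-carboxy-2-oxo-2H-pyran-4-yl)-6,7-dihydroxy-1,2-dihydronaphthalene-2,3-dicarboxylic acid
Conditions: BBr3 (12 equiv), CH2Cl2, −78 °C to rt; then H2O, 0 °C
Reagents that add atoms: none
Why: Lewis-acid dealkylation: BBr3 binds each ether and ester oxygen and bromide removes all five methyl groups by alkyl–oxygen cleavage (SN2 at CH3), so the two stereocentres with their acidic protons never meet base, and hydrolysis of the borates should release the catechol triacid.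

Compound list
1 | methyl 3-methylbut-2-enoate | CC(C)=CC(=O)OC | starting material
2 | dimethyl oxalate | COC(=O)C(=O)OC | starting material
3 | methyl 4-methyl-2-oxo-2H-pyran-6-carboxylate | Cc1cc(C(=O)OC)oc(=O)c1 | intermediate
4 | methyl 4-formyl-2-oxo-2H-pyran-6-carboxylate | O=Cc1cc(C(=O)OC)oc(=O)c1 | intermediate
5 | dimethyl 2-(dimethoxyphosphoryl)butanedioate | COC(=O)CC(C(=O)OC)P(=O)(OC)OC | starting material
6 | dimethyl (E)-2-{[6-(methoxycarbonyl)-2-oxo-2H-pyran-4-yl]methylidene}butanedioate (pyranone trans to the C2 ester) | COC(=O)C/C(C(=O)OC)=C\c1cc(C(=O)OC)oc(=O)c1 | intermediate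
7 | dimethyl 2-formyl-3-{(E)-[6-(methoxycarbonyl)-2-oxo-2H-pyran-4-yl]methylidene}butanedioate (C3 enolised, drawn as the aldehyde) | COC(=O)C(C=O)/C(C(=O)OC)=C\c1cc(C(=O)OC)oc(=O)c1 | intermediate
8 | dimethyl (2E,3E)-2-{[6-(methoxycarbonyl)-2-oxo-2H-pyran-4-yl]methylidene}-3-{[(4-methylbenzenesulfonyl)oxy]methylidene}butanedioate (tosyloxy cis to C2, pyranone cis to C3) | Cc1ccc(S(=O)(=O)O/C=C(C(=O)OC)\C(C(=O)OC)=C/c2cc(C(=O)OC)oc(=O)c2)cc1 | intermediate
9 | 1,2-dibromo-4,5-dimethoxybenzene | COc1cc(Br)c(Br)cc1OC | starting material
10 | 2,2'-(4,5-dimethoxy-1,2-phenylene)bis(4,4,5,5-tetramethyl-1,3,2-dioxaborolane) | COc1cc(B2OC(C)(C)C(C)(C)O2)c(B2OC(C)(C)C(C)(C)O2)cc1OC | intermediate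
11 | dimethyl (2E,3E)-2-{[4,5-dimethoxy-2-(4,4,5,5-tetramethyl-1,3,2-dioxaborolan-2-yl)phenyl]methylidene}-3-{[6-(methoxycarbonyl)-2-oxo-2H-pyran-4-yl]methylidene}butanedioate (aryl cis to C2) | COc1cc(/C=C(C(=O)OC)\C(C(=O)OC)=C/c2cc(C(=O)OC)oc(=O)c2)c(B2OC(C)(C)C(C)(C)O2)cc1OC | intermediate
12 | dimethyl (1R,2R)-6,7-dimethoxy-1-[6-(methoxycarbonyl)-2-oxo-2H-pyran-4-yl]-1,2-dihydronaphthalene-2,3-dicarboxylate (cis) | COC(=O)C1=Cc2cc(OC)c(OC)cc2[C@@H](c2cc(C(=O)OC)oc(=O)c2)[C@H]1C(=O)OC | intermediate
13 | dimethyl (1R,2S)-6,7-dimethoxy-1-[6-(methoxycarbonyl)-2-oxo-2H-pyran-4-yl]-1,2-dihydronaphthalene-2,3-dicarboxylate (trans) | COC(=O)C1=Cc2cc(OC)c(OC)cc2[C@@H](c2cc(C(=O)OC)oc(=O)c2)[C@@H]1C(=O)OC | intermediate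
14 | (1R,2S)-1-(6-carboxy-2-oxo-2H-pyran-4-yl)-6,7-dihydroxy-1,2-dihydronaphthalene-2,3-dicarboxylic acid (trans) | O=C(O)C1=Cc2cc(O)c(O)cc2[C@@H](c2cc(C(=O)O)oc(=O)c2)[C@@H]1C(=O)O | target

Total step count: 9. Longest linear sequence: 8 (steps 1–5, then 7–9); step 6 is the convergent branch.

Steps most likely to fail

1. Step 7. The second aryl–boron bond may be lost by protodeboronation before it reaches rhodium, the aryl group may be delivered to C2 with five-membered ring closure, the facial selectivity at C1 may be poor, or the lactone may open in the basic aqueous medium. The fallback changes the ring-closing mechanism from aryl–rhodium conjugate addition to carbopalladation. Setting out from 8, commercial (2-bromo-4,5-dimethoxyphenyl)boronic acid is coupled at the enol tosylate (Pd(OAc)2, the BINAP enantiomer that leads to the 1R series in the subsequent ring closure, K3PO4, toluene/H2O, 40 °C) to give the bromoaryl bis(ylidene)succinate F1, which is not isolated. Sodium formate is then added and the mixture heated to 90 °C, so that oxidative addition into the C–Br bond, 6-endo carbopalladation of C1=C2 and formate reduction of the palladium enolate (asymmetric reductive Heck reaction) close C8a–C1. Both bonds to the arene are still made in one flask, and the sequence returns to the route at 12.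

2. Step 8. DBU may also remove the C1 proton (vinylogous to the lactone carbonyl), which would erode the optical purity, or the C3=C4 bond may migrate to C2=C3 and the ring then oxidise in air to the naphthalene. The fallback replaces selective epimerisation by classical resolution. Setting out from 13 of lowered optical purity, the three methyl esters are hydrolysed under neutral conditions (Me3SnOH, 1,2-dichloroethane, 80 °C) to the (1R,2S) triacid dimethyl ether F2. F2 is crystallised with 1-phenylethylamine, whichever enantiomer precipitates the (1R,2S) acid, as the mono(1-phenylethylammonium) salt F3, and the acid is set free with dilute HCl. BBr3 (CH2Cl2, −78 °C to rt) then cleaves the two aryl methyl ethers, which returns to the route at 14.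

3. Step 2. The aldehyde may be over-oxidised to the acid, or the electron-poor pyranone may decompose under the selenium conditions. The fallback replaces direct oxidation by halogenation and oxidation. Setting out from 3, radical bromination (NBS, AIBN, PhCF3, 80 °C) gives methyl 4-(bromomethyl)-2-oxo-2H-pyran-6-carboxylate F4, and Kornblum oxidation of F4 (DMSO, NaHCO3, 80 °C) returns to the route at 4.

Further compounds
F1 | step 7 | dimethyl (2E,3E)-2-[(2-bromo-4,5-dimethoxyphenyl)methylidene]-3-{[6-(methoxycarbonyl)-2-oxo-2H-pyran-4-yl]methylidene}butanedioate | COc1cc(/C=C(C(=O)OC)\C(C(=O)OC)=C/c2cc(C(=O)OC)oc(=O)c2)c(Br)cc1OC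
F2 | step 8 | (1R,2S)-1-(6-carboxy-2-oxo-2H-pyran-4-yl)-6,7-dimethoxy-1,2-dihydronaphthalene-2,3-dicarboxylic acid | O=C(O)C1=Cc2cc(OC)c(OC)cc2[C@@H](c2cc(C(=O)O)oc(=O)c2)[C@@H]1C(=O)O
F3 | step 8 | mono(1-phenylethylammonium) salt of F2 (pyranone carboxylate; one amine enantiomer, its stereochemistry not shown) | O=C(O)C1=Cc2cc(OC)c(OC)cc2[C@@H](c2cc(C(=O)[O-])oc(=O)c2)[C@@H]1C(=O)O.CC([NH3+])c1ccccc1
F4 | step 2 | methyl 4-(bromomethyl)-2-oxo-2H-pyran-6-carboxylate | BrCc1cc(C(=O)OC)oc(=O)c1
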